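## Analysis of the target

The target 24 is a depsidone. Benzene rings A and C are joined twice, by the ester A4–C(=O)–O–Cb and by the diaryl ether A5–O–Ca, and these two links make the seven-membered ring B. Ring C is fused across Ce–Cf to the five-membered lactone ring D. Ring A carries OMe (A1), H (A2), CH3 (A3), the ester carbonyl (A4), the ether oxygen (A5) and CH3 (A6). Ring C has no hydrogen and reads Ca (ether O), Cb (ester O), Cc (CH3), Cd (OH), Ce (lactone C=O), Cf (hemiacetal carbon of ring D). The only stereocentre is that hemiacetal carbon, (R) in 24; it has no partner centre, and because a 3-hydroxyphthalide can open to a formyl acid it is labile to acid, base and heat. Other sensitive groups are the aryl ester of ring B (base, nucleophiles) and the phenol para to the ether oxygen (oxidants). The difficulty lies in a hexasubstituted ring C with four kinds of substituent in fixed order, in two ring B C–O bonds that each sit between two ortho substituents, and in a stereocentre that must be set on a stable derivative and freed last. The strategy rests on ring C with Ca and Cb adjacent and ring D fused at Ce–Cf: this is the pattern left when a phthalide-fused aryne across Ca–Cb adds the O–H of a carboxylic acid, and such an aryne forms when a 1,3-diyne and an ester-tethered alkyne cyclise.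

## Retrosynthetic reasoning

**24 to 23.** The O–H of the hemiacetal is traced back to a benzyl carbonate on the same oxygen. A carbonate is configurationally stable, and hydrogenolysis removes it without acid or base and without touching the C–O bond at the stereocentre. An ordinary ester would need base or acid for removal, and either would open the hemiacetal and racemise it.

**23 to 22 to 21.** The stereocentre is set on racemic lactol 22 by an acylative dynamic kinetic resolution, which uses the very lability of the centre: the enantiomers of 22 interconvert through the ring-opened form while a chiral acyl-transfer catalyst converts one of them. Lactol 22 comes from 21 by hydrolysis of two acetals at once, the methyl acetal of ring D and the methoxymethyl ether on the Cd oxygen.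

**21 to 20 (ring B, bond A5–O–Ca).** The ether bond is cut so that the oxygen stays on ring A and Ca carries iodine. The reverse polarity, a hydroxyl on Ca coupled with a ring A sulfonate, was set aside. A free hydroxyl on Ca beside the ester oxygen on Cb is a catechol monoester, and under the base a metal-catalysed etherification needs, the aroyl group can migrate to the Ca oxygen. The phenoxide this would leave on Cb is para to the lactone carbonyl, so the migration is favoured, and ring B would close with ester and ether exchanged. With the ring A phenoxide as nucleophile no hydroxyl ever sits next to the ester on ring C, the oxygen atom that 1 already carries is kept, and no oxidation of ring C is needed.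

**20 back to 16.** Phenol 20 comes from sulfonate 19 by sulfonyl transfer to fluoride. The sulfonate thus serves as a heat-, acid- and Lewis-acid-stable mask of the ring A phenol that also deactivates ring A towards electrophiles. Ether 19 comes from phenol 18, protected so that the copper step meets a single phenoxide. Iodide 18 comes from phenol 17: the free Cd hydroxyl directs the electrophile to its para position Ca, the only open position of ring C. Phenol 17 comes from methyl ether 16 by chelation-controlled demethylation next to the lactone carbonyl.

**16 to 14 and 4 (key disconnection).** Three bonds are cut at once: Cc–Cd and Ce–Cf of ring C and the Cb–O ester bond. This returns the acyclic triyne ester 14 and the ring A acid 4 through benzyne 15. All six positions of ring C are fixed by the choice of two acetylenic pieces: the diyne terminus carries the Cc methyl, the ynol ether carbon becomes Cd with its oxygen, and the acetal carbon of the tether becomes the ring D hemiacetal carbon at the correct oxidation level. The forward step has to cyclise before the acid attacks the ynol ether or the acylal, and has to deliver the acid oxygen to Cb.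

**14 to 7 and 12.** The acylal C–O bond is cut between the acetal carbon and the carboxylate oxygen. Acetal 7 is activated as the chloro ether 13 and alkylates carboxylate salt 12, so the free ynol ether acid is never handled.

**7 and 12 to starting materials.** Acetal 7 comes from diynol 5 by oxidation to 6 and acetalisation. Salt 12 comes from methoxyacetylene 10 by metalation (11) and carboxylation, and 10 from chloroacetal 8 by double elimination (9). Methoxy is chosen on the alkyne because it has no β-hydrogen and cannot fragment to a ketene on heating.

**4 to 1.** Acid 4 comes from 1 in three steps: methylation of the free 4-hydroxyl (2), sulfonylation of the chelated 2-hydroxyl (3), and cleavage of the methyl ester at the methyl carbon, which spares the sulfonate.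

## Alternatives that were turned down

**Alternative 1:** The ether bond A5–O is cut with ring A held as a cyclohexadiene. In the forward step a phenoxide on Ca adds to the β-carbon of an enol-triflate ester and expels triflate, closing ring B to the dihydrodepsidone A1; ring A is aromatised afterwards.
- For it: the ether forms by addition–elimination at an activated sp2 carbon, without a metal and under mild base. On this one bond it is stronger than the copper coupling of the chosen route.
- Against it: the nucleophile is again a free Ca hydroxyl beside the Cb ester, so the acyl-migration problem returns, here with an even more electrophilic vinylogous acyl group. The fully substituted ring C, with three oxygens, a benzyl ester and an acetal, must be built separately, and that is the real problem of the target. The dehydrogenation of ring A must spare an electron-rich ring C that is easily oxidised to a quinone.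
- Comparison: the chosen route makes ring C, ring D and the ester in one step from acyclic pieces and closes ring B without a hydroxyl next to the ester.

**Alternative 2:** The lactone O–CH2 bond of ring D is cut back to a depsidone with a carboxylic acid on Ce and a methyl on Cf. In the forward step PhI(OAc)2 and I2 under light generate the carboxyl radical, which abstracts hydrogen from the flanking methyl; the oxidised benzylic carbon is captured by the carboxylate to give the phthalide A2.
- For it: ring C starts from simple β-orcinol-type chemistry, and the hydrogen transfer picks the Cf methyl by proximity among four aryl methyls. This is cleaner site control than any intermolecular oxidation, and it avoids polyynes altogether.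
- Against it: A2 is one oxidation level below the lactol, so a second benzylic oxidation is needed, now undirected and in competition with three aryl methyls. The iodinating medium can attack the electron-rich ring A at A2. The whole depsidone, ring B included, must exist before the step.
- Comparison: the chosen route carries the hemiacetal carbon at its final oxidation level from the start, as the acetal carbon of the tether, and needs no C–H oxidation.

**Alternative 3:** Ring C is cut at Ce–Cf and Cb–Cc. In the forward step a five-carbon β-keto ester adds through its central carbon to the β-carbon of an α-aryloxy enoate, and its ethyl methylene then condenses on the enoate ester carbon to give the cyclohexane-1,3-dione A3, which is aromatised later.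
- For it: every step is classical and scalable, and it is the same annulation by which β-orsellinates are made. The ring A–O–Ca bond is formed as a simple O-alkylation before ring C exists. On precedent and on the ether bond it is stronger than the chosen route.
- Against it: the α-oxygen and the acetal-bearing β-carbon make the enoate a poor acceptor. The condensation must go through the less acidic methylene. A3 is a mixture of stereoisomers and tautomers that must be dehydrogenated in the presence of an acid-sensitive acetal and a halogenation-prone ring A. After that come phenol differentiation, seven-membered lactonisation, ring D closure and the resolution.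
- Comparison: the chosen route delivers an aromatic, fully differentiated ring C directly with the depside ester in place, in fewer steps after the ring-forming event.

Key step: step 8

Assumption: the hemiacetal carbon of 24 is taken to be configurationally stable only in neutral, aprotic media at or below room temperature; the enantiomer of benzotetramisole that gives (S)-23 is fixed by a trial on 22.

## Route

Step 1
Reactants: 1 atraric acid (methyl 2,4-dihydroxy-3,6-dimethylbenzoate)
Product: 2 methyl 2-hydroxy-4-methoxy-3,6-dimethylbenzoate
Conditions: MeI (1.1 equiv), K2CO3 (1.1 equiv), acetone, reflux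
Reagents that add atoms: iodomethane, CI
Why: Williamson ether synthesis; the 2-hydroxyl is hydrogen-bonded to the ester carbonyl and flanked by two ortho groups, so the weak base should alkylate only the 4-hydroxyl.

Step 2
Reactants: 2 methyl 2-hydroxy-4-methoxy-3,6-dimethylbenzoate
Product: 3 methyl 4-methoxy-3,6-dimethyl-2-[(trifluoromethylsulfonyl)oxy]benzoate
Conditions: Tf2O, pyridine, CH2Cl2, 0 °C → rt
Reagents that add atoms: trifluoromethanesulfonic anhydride, O=S(=O)(OS(=O)(=O)C(F)(F)F)C(F)(F)F
Why: O-sulfonylation of a phenol; the strongly electrophilic anhydride overcomes the chelation and crowding of the salicylate hydroxyl.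

Step 3
Reactants: 3 methyl 4-methoxy-3,6-dimethyl-2-[(trifluoromethylsulfonyl)oxy]benzoate
Product: 4 4-methoxy-3,6-dimethyl-2-[(trifluoromethylsulfonyl)oxy]benzoic acid
Conditions: LiI (4 equiv), EtOAc, reflux; then 1 M HCl
Reagents that add atoms: none
Why: SN2 dealkylation of a methyl ester by iodide at the methyl carbon; it needs no attack on the doubly ortho-substituted carbonyl and avoids hydroxide, which would cleave the sulfonate at sulfur.

Step 4
Reactants: 5 hexa-2,4-diyn-1-ol
Product: 7 1,1-dimethoxyhexa-2,4-diyne, via hexa-2,4-diynal 6 (not isolated)
Conditions: MnO2, CH2Cl2, rt; filter; HC(OMe)3, MeOH, TsOH (cat.), rt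
Reagents that add atoms: trimethyl orthoformate, COC(OC)OC; methanol, CO
Why: MnO2 oxidation of a propargylic alcohol followed by acid-catalysed acetalisation with orthoformate as water scavenger; the volatile, sensitive ynal is carried on in solution.

Step 5
Reactants: 8 chloroacetaldehyde dimethyl acetal (2-chloro-1,1-dimethoxyethane)
Product: 10 methoxyacetylene (methoxyethyne), via sodium methoxyacetylide 9 (not isolated)
Conditions: NaNH2 (3 equiv), liq. NH3, –33 °C; evaporate NH3; cold sat. aq. NaCl, –20 °C; distil into THF at –78 °C
Reagents that add atoms: none
Why: twofold base-induced elimination (methanol, then HCl) to the acetylide, the standard preparation of 1-alkoxyalkynes from chloroacetals; the low-boiling ynol ether is collected directly as a cold THF solution.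

Step 6
Reactants: 10 methoxyacetylene
Product: 12 lithium 3-methoxyprop-2-ynoate, via lithium methoxyacetylide 11 (not isolated)
Conditions: n-BuLi (1.0 equiv), THF, –78 °C; CO2, –78 → 0 °C; evaporate
Reagents that add atoms: n-butyllithium, [Li]CCCC; carbon dioxide, O=C=O
Why: deprotonation of a terminal alkyne and carboxylation of the acetylide; the push–pull salt is kept as such because the free acid could add to its own ynol ether.

Step 7
Reactants: 7 1,1-dimethoxyhexa-2,4-diyne; 12 lithium 3-methoxyprop-2-ynoate
Product: 14 (±)-1-methoxyhexa-2,4-diyn-1-yl 3-methoxyprop-2-ynoate, via 1-chloro-1-methoxyhexa-2,4-diyne 13 (not isolated)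
Conditions: 7, AcCl (1.05 equiv), ZnCl2 (1 mol%), CH2Cl2, 0 °C → rt; then 12, THF–DMF, –20 °C → rt
Reagents that add atoms: none
Why: Lewis-acid-catalysed exchange of one acetal methoxy group for chloride, then O-alkylation of the carboxylate by the α-chloro ether, the usual way to acyloxy acetals; attack at the oxygen-bearing carbon is favoured because the positive charge of the ion pair is centred there.

Step 8
Reactants: 14 (±)-1-methoxyhexa-2,4-diyn-1-yl 3-methoxyprop-2-ynoate; 4 4-methoxy-3,6-dimethyl-2-[(trifluoromethylsulfonyl)oxy]benzoic acid
Product: 16 (±)-3,7-dimethoxy-6-methyl-1-oxo-1,3-dihydroisobenzofuran-5-yl 4-methoxy-3,6-dimethyl-2-[(trifluoromethylsulfonyl)oxy]benzoate, via phthalide-fused benzyne 15 (not isolated)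
Conditions: 4 (3 equiv), PhCl (0.02 M), 100 °C, sealed vessel
Reagents that add atoms: none
Why: Proposed new method: on heating, the 1,3-diyne of 14 and the tethered alkoxypropiolate should combine in a [4+2] sense (concerted, or stepwise through a diradical after the first bond) to give benzyne 15, across which the O–H of acid 4 then adds; the closest known reaction type is the thermal hexadehydro-Diels–Alder cyclisation of ester-tethered triynes bearing silyl or alkyl alkynes, whose phthalide-fused benzynes are captured by carboxylic acids as aryl esters, and what is new is the alkoxyalkyne as two-carbon partner and the acetal carbon in the tether. Ring D closes when the diyne terminus Cf bonds to the tether-bound alkyne carbon Ce, a five-membered closure over the three-atom tether with both alkynes exo to the new ring, and ring C closes as the six-membered ring of the cycloaddition through the second bond Cc–Cd. No stereocentre is formed and the acetal carbon stays racemic. The step needs the acid oxygen on Cb and hydrogen on Ca: the fused five-membered ring pinches the aryne angle at Ca and opens it at Cb, which makes Cb the electrophilic end, and the inductively withdrawing acetal carbon on Cf favours negative charge building up on Ca. The step also needs the ynol ether and the acylal to outlast the acid until cyclisation: the ester on the alkyne carbon that would be protonated lowers the basicity of the ynol ether much as in a β-alkoxyacrylate, methoxy has no β-hydrogen for loss of a ketene, and the non-polar medium disfavours ionisation at the acetal carbon. The acid is used in excess and the surplus is recovered by extraction into aqueous NaHCO3.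

Step 9
Reactants: 16 (±)-3,7-dimethoxy-6-methyl-1-oxo-1,3-dihydroisobenzofuran-5-yl 4-methoxy-3,6-dimethyl-2-[(trifluoromethylsulfonyl)oxy]benzoate
Product: 17 (±)-7-hydroxy-3-methoxy-6-methyl-1-oxo-1,3-dihydroisobenzofuran-5-yl 4-methoxy-3,6-dimethyl-2-[(trifluoromethylsulfonyl)oxy]benzoate
Conditions: BCl3 (3 equiv), CH2Cl2, –78 → 0 °C; MeOH, 0 °C
Reagents that add atoms: none
Why: chelation-controlled demethylation; BCl3 bridges the lactone carbonyl and the adjacent Cd methoxy oxygen, while the ring A methoxy group has no neighbouring carbonyl and should survive. Any chloride exchanged in at the ring D acetal carbon is returned to the methyl acetal by the methanol quench.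

Step 10
Reactants: 17 (±)-7-hydroxy-3-methoxy-6-methyl-1-oxo-1,3-dihydroisobenzofuran-5-yl 4-methoxy-3,6-dimethyl-2-[(trifluoromethylsulfonyl)oxy]benzoate
Product: 18 (±)-7-hydroxy-4-iodo-3-methoxy-6-methyl-1-oxo-1,3-dihydroisobenzofuran-5-yl 4-methoxy-3,6-dimethyl-2-[(trifluoromethylsulfonyl)oxy]benzoate
Conditions: NIS (1.05 equiv), TFA (10 mol%), MeCN, 0 °C → rt
Reagents that add atoms: N-iodosuccinimide, O=C1CCC(=O)N1I
Why: electrophilic aromatic iodination; Ca is para to the free hydroxyl, meta to the lactone carbonyl and the only open position of ring C, whereas the one open position of ring A is deactivated by the para sulfonate and the meta ester.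

Step 11
Reactants: 18 (±)-7-hydroxy-4-iodo-3-methoxy-6-methyl-1-oxo-1,3-dihydroisobenzofuran-5-yl 4-methoxy-3,6-dimethyl-2-[(trifluoromethylsulfonyl)oxy]benzoate
Product: 19 (±)-4-iodo-3-methoxy-7-(methoxymethoxy)-6-methyl-1-oxo-1,3-dihydroisobenzofuran-5-yl 4-methoxy-3,6-dimethyl-2-[(trifluoromethylsulfonyl)oxy]benzoate
Conditions: MOMCl (1.5 equiv), iPr2NEt (2 equiv), CH2Cl2, 0 °C → rt
Reagents that add atoms: chloromethyl methyl ether, COCCl
Why: O-alkylation of the only free hydroxyl with a small, reactive α-chloro ether; the acetal protecting group removes the para-phenoxide that would slow the copper step and later falls off together with the ring D methyl acetal.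

Step 12
Reactants: 19 (±)-4-iodo-3-methoxy-7-(methoxymethoxy)-6-methyl-1-oxo-1,3-dihydroisobenzofuran-5-yl 4-methoxy-3,6-dimethyl-2-[(trifluoromethylsulfonyl)oxy]benzoate
Product: 20 (±)-4-iodo-3-methoxy-7-(methoxymethoxy)-6-methyl-1-oxo-1,3-dihydroisobenzofuran-5-yl 2-hydroxy-4-methoxy-3,6-dimethylbenzoate
Conditions: Bu4NF (1.5 equiv), THF, 0 °C → rt; aq. NH4Cl
Reagents that add atoms: none
Why: cleavage of an aryl triflate by attack of fluoride at sulfur; fluoride is a poor nucleophile towards the hindered 2,6-disubstituted benzoate and the lactone, and the aryl iodide and both acetals are inert to it.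

Step 13
Reactants: 20 (±)-4-iodo-3-methoxy-7-(methoxymethoxy)-6-methyl-1-oxo-1,3-dihydroisobenzofuran-5-yl 2-hydroxy-4-methoxy-3,6-dimethylbenzoate
Product: 21 racemic depsidone with rings A to D closed (ether A5–O–Ca, ester A4–C(=O)–O–Cb), OMe on the ring D acetal carbon and a methoxymethyl ether on the Cd oxygen
Conditions: CuI (20 mol%), N,N-dimethylglycine hydrochloride (40 mol%), Cs2CO3 (3 equiv), dioxane (0.01 M), 90 °C
Reagents that add atoms: none
Why: intramolecular Ullmann ether synthesis; the depside ester holds the ring A phenoxide next to the C–I bond, so the seven-membered ring B closes by coupling of the single phenoxide with the aryl iodide at high dilution. No hydroxyl lies beside the ester on ring C, so the acyl group cannot migrate.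

Step 14
Reactants: 21 racemic depsidone methyl acetal with the methoxymethyl ether on Cd
Product: 22 racemic lactol: the depsidone with OH on the ring D hemiacetal carbon and free Cd–OH (racemate of 24)
Conditions: 3 M HCl, THF, 50 °C
Reagents that add atoms: water, O
Why: acid hydrolysis of two acetals through oxocarbenium ions, the aryl methoxymethyl ether and the 3-methoxyphthalide; the aryl ester of ring B and the lactone are stable to aqueous acid. The stereocentre is not yet set.

Step 15
Reactants: 22 racemic lactol
Product: 23 benzyl carbonate of the ring D hemiacetal oxygen, (S) at the acetal carbon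
Conditions: (BnOCO)2O (1.5 equiv), benzotetramisole (10 mol%, the enantiomer that delivers the (S)-carbonate), iPr2NEt (0.3 equiv), CHCl3, 0 °C
Reagents that add atoms: dibenzyl dicarbonate, O=C(OCc1ccccc1)OC(=O)OCc1ccccc1
Why: acylative dynamic kinetic resolution of a 3-hydroxyphthalide; the enantiomers of 22 interconvert through the ring-opened formyl carboxylate under the amine base, and the chiral N-acyl isothiouronium ion transfers the benzyloxycarbonyl group faster to one of them, so the stereocentre is set by the catalyst. The hydrogen-bonded, doubly flanked Cd phenol should not compete, and a carbonate formed there would fall off in step 16.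

Step 16
Reactants: 23 (S)-benzyl carbonate
Product: 24 the target, (R)-lactol
Conditions: H2 (1 atm), 5% Pd/C, EtOAc, 0 °C; filter, concentrate cold
Reagents that add atoms: none
Why: hydrogenolysis of the benzyl–oxygen bond gives a carbonic acid monoester that loses CO2. The C–O bond at the stereocentre is never broken, so the configuration is retained; the descriptor changes from S to R only because the carbonate oxygen outranks the ring oxygen and the hydroxyl does not. The conditions are neutral, aprotic and cold.

## Compound list

1 | atraric acid (methyl 2,4-dihydroxy-3,6-dimethylbenzoate) | COC(=O)c1c(C)cc(O)c(C)c1O | starting material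
2 | methyl 2-hydroxy-4-methoxy-3,6-dimethylbenzoate | COC(=O)c1c(C)cc(OC)c(C)c1O | intermediate
3 | methyl 4-methoxy-3,6-dimethyl-2-[(trifluoromethylsulfonyl)oxy]benzoate | COC(=O)c1c(C)cc(OC)c(C)c1OS(=O)(=O)C(F)(F)F | intermediate
4 | 4-methoxy-3,6-dimethyl-2-[(trifluoromethylsulfonyl)oxy]benzoic acid | COc1cc(C)c(C(=O)O)c(OS(=O)(=O)C(F)(F)F)c1C | intermediate
5 | hexa-2,4-diyn-1-ol | CC#CC#CCO | starting material
6 | hexa-2,4-diynal | CC#CC#CC=O | intermediate
7 | 1,1-dimethoxyhexa-2,4-diyne | CC#CC#CC(OC)OC | intermediate
8 | chloroacetaldehyde dimethyl acetal | COC(CCl)OC | starting material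
9 | sodium methoxyacetylide | [Na+].[C-]#COC | intermediate
10 | methoxyacetylene | C#COC | intermediate
11 | lithium methoxyacetylide | [Li+].[C-]#COC | intermediate
12 | lithium 3-methoxyprop-2-ynoate | [Li+].[O-]C(=O)C#COC | intermediate
13 | 1-chloro-1-methoxyhexa-2,4-diyne (racemic) | CC#CC#CC(Cl)OC | intermediate
14 | 1-methoxyhexa-2,4-diyn-1-yl 3-methoxyprop-2-ynoate (racemic) | CC#CC#CC(OC)OC(=O)C#COC | intermediate
15 | 3,7-dimethoxy-6-methyl-4,5-didehydroisobenzofuran-1(3H)-one (benzyne, racemic) | COC1OC(=O)C2=C1C#CC(C)=C2OC | intermediate
16 | 3,7-dimethoxy-6-methyl-1-oxo-1,3-dihydroisobenzofuran-5-yl 4-methoxy-3,6-dimethyl-2-[(trifluoromethylsulfonyl)oxy]benzoate (racemic) | COc1cc(C)c(C(=O)Oc2cc3C(OC)OC(=O)c3c(OC)c2C)c(OS(=O)(=O)C(F)(F)F)c1C | intermediate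
17 | 7-hydroxy-3-methoxy-6-methyl-1-oxo-1,3-dihydroisobenzofuran-5-yl 4-methoxy-3,6-dimethyl-2-[(trifluoromethylsulfonyl)oxy]benzoate (racemic) | COc1cc(C)c(C(=O)Oc2cc3C(OC)OC(=O)c3c(O)c2C)c(OS(=O)(=O)C(F)(F)F)c1C | intermediate
18 | 7-hydroxy-4-iodo-3-methoxy-6-methyl-1-oxo-1,3-dihydroisobenzofuran-5-yl 4-methoxy-3,6-dimethyl-2-[(trifluoromethylsulfonyl)oxy]benzoate (racemic) | COc1cc(C)c(C(=O)Oc2c(I)c3C(OC)OC(=O)c3c(O)c2C)c(OS(=O)(=O)C(F)(F)F)c1C | intermediate
19 | 4-iodo-3-methoxy-7-(methoxymethoxy)-6-methyl-1-oxo-1,3-dihydroisobenzofuran-5-yl 4-methoxy-3,6-dimethyl-2-[(trifluoromethylsulfonyl)oxy]benzoate (racemic) | COc1cc(C)c(C(=O)Oc2c(I)c3C(OC)OC(=O)c3c(OCOC)c2C)c(OS(=O)(=O)C(F)(F)F)c1C | intermediate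
20 | 4-iodo-3-methoxy-7-(methoxymethoxy)-6-methyl-1-oxo-1,3-dihydroisobenzofuran-5-yl 2-hydroxy-4-methoxy-3,6-dimethylbenzoate (racemic) | COc1cc(C)c(C(=O)Oc2c(I)c3C(OC)OC(=O)c3c(OCOC)c2C)c(O)c1C | intermediate
21 | depsidone methyl acetal with methoxymethyl ether on the Cd oxygen (racemic) | COc1cc(C)c2c(c1C)Oc1c(c(C)c(OCOC)c3c1C(OC)OC3=O)OC2=O | intermediate
22 | depsidone lactol, racemate of the target | COc1cc(C)c2c(c1C)Oc1c(c(C)c(O)c3c1C(O)OC3=O)OC2=O | intermediate
23 | benzyl carbonate of the depsidone lactol, (S) at the acetal carbon | COc1cc(C)c2c(c1C)Oc1c(c(C)c(O)c3c1[C@H](OC(=O)OCc4ccccc4)OC3=O)OC2=O | intermediate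
24 | CNP0255863.1, depsidone lactol, (R) at the hemiacetal carbon | COc1cc(C)c2c(c1C)Oc1c(c(C)c(O)c3c1[C@H](O)OC3=O)OC2=O | target

## Step count and least certain steps

Total: 16 steps. Longest linear sequence: 12 steps (steps 5, 6, 7, 8 to 16; equally steps 1, 2, 3, 8 to 16).

**Step 8 (key step, proposed new method).** The acid may add across the ynol ether, or exchange at the acylal carbon, before the triyne cyclises; the donor-substituted alkyne may also react more slowly than the silyl and alkyl alkynes on which the reaction is established. The fallback uses only known chemistry and replaces the ynol ether by a silyl alkyne. It sets out from 7: the chloro ether 13 is made as in step 7 and treated with 3-(trimethylsilyl)propiolic acid and iPr2NEt to give 1-methoxyhexa-2,4-diyn-1-yl 3-(trimethylsilyl)prop-2-ynoate F1. Heating F1 with acid 4 as in step 8 should give the silyl depside 3-methoxy-6-methyl-1-oxo-7-(trimethylsilyl)-1,3-dihydroisobenzofuran-5-yl 4-methoxy-3,6-dimethyl-2-[(trifluoromethylsulfonyl)oxy]benzoate F2. Ipso-borodesilylation with BCl3, directed by the neighbouring lactone carbonyl, and a methanol quench give the dimethyl arylboronate F3, which is oxidised without isolation by NaBO3·4H2O in THF–water. The fallback comes back to the route at phenol 17.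

**Step 13.** Oxidative addition at the doubly ortho-substituted iodide may be slow, so that hydrodeiodination takes over; under hot base the ring A phenoxide may also attack Cb and displace the carboxylate in a Smiles-type aryl migration. The fallback reverses the polarity of the ether formation and sets out from 17. Oxidation with (KSO3)2NO in buffered aqueous MeCN gives the acyloxy quinone F4, and Na2S2O4 reduces it at once to the hydroquinone F5. Pd(OAc)2 with di-tert-butyl(2',4',6'-triisopropylbiphenyl-2-yl)phosphine and K3PO4 in toluene at 80 °C couples the new Ca hydroxyl with the ring A triflate to the depsidone methyl acetal with free Cd hydroxyl F6. Hydrolysis as in step 14 brings the fallback back at 22. The known weakness of this fallback is acyl migration in F5; the hindered aroyl group and the mildest workable base are relied on to hold it back.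

**Step 15.** The aryloxy group next to the hemiacetal carbon may lower the selectivity of acyl transfer, and an uncatalysed acylation through the ring-opened carboxylate may erode it further. The fallback is a classical resolution and sets out from 22. Benzyl chloroformate and pyridine give the racemic benzyl carbonate F7, which is separated by preparative chromatography on a chiral stationary phase into 23 and its (R)-enantiomer F8. F8 is hydrogenolysed as in step 16 to the racemising lactol 22 and recycled. The fallback comes back at 23.

**Step 16.** The freed hemiacetal may epimerise by ring opening on the catalyst or during isolation, and hydrogen may cleave the benzylic C–O bond of ring D. The fallback removes the carbonate without hydrogen and sets out from 22. Resolution as in step 15 with diallyl dicarbonate gives the allyl carbonate of the depsidone lactol, (S) at the acetal carbon, F9. Pd(PPh3)4 (zerovalent palladium, catalytic) with dimedone in THF at 0 °C then transfers the allyl group to the weakly acidic scavenger, and the carbonic acid monoester loses CO2. The fallback comes back at the target 24.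

**Step 7.** The conjugated chloro ether may ionise towards allenyl products or polymerise, and the acylal may decompose on purification. The fallback forms the other C–O bond of the acylal and sets out from 6 (isolated after the MnO2 oxidation of step 4) and 12. Salt 12 and 2,4,6-trichlorobenzoyl chloride give the mixed anhydride 3-methoxyprop-2-ynoic 2,4,6-trichlorobenzoic anhydride F10. Aldehyde 6 with one equivalent of methanol and Et3N stands in equilibrium with the hemiacetal 1-methoxyhexa-2,4-diyn-1-ol F11, whose hydroxyl is acylated by F10 at the less hindered carbonyl under DMAP catalysis. The fallback comes back at 14.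

## Further compounds

F1 | step 8 | 1-methoxyhexa-2,4-diyn-1-yl 3-(trimethylsilyl)prop-2-ynoate (racemic) | CC#CC#CC(OC)OC(=O)C#C[Si](C)(C)C
F2 | step 8 | 3-methoxy-6-methyl-1-oxo-7-(trimethylsilyl)-1,3-dihydroisobenzofuran-5-yl 4-methoxy-3,6-dimethyl-2-[(trifluoromethylsulfonyl)oxy]benzoate (racemic) | COc1cc(C)c(C(=O)Oc2cc3C(OC)OC(=O)c3c([Si](C)(C)C)c2C)c(OS(=O)(=O)C(F)(F)F)c1C
F3 | step 8 | dimethyl arylboronate at Cd of the depside (racemic) | COc1cc(C)c(C(=O)Oc2cc3C(OC)OC(=O)c3c(B(OC)OC)c2C)c(OS(=O)(=O)C(F)(F)F)c1C
F4 | step 13 | acyloxy quinone of the depside (racemic) | COc1cc(C)c(C(=O)OC2=C(C)C(=O)C3=C(C(OC)OC3=O)C2=O)c(OS(=O)(=O)C(F)(F)F)c1C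
F5 | step 13 | hydroquinone of the depside with hydroxyls on Ca and Cd (racemic) | COc1cc(C)c(C(=O)Oc2c(O)c3C(OC)OC(=O)c3c(O)c2C)c(OS(=O)(=O)C(F)(F)F)c1C
F6 | step 13 | depsidone methyl acetal with free Cd hydroxyl (racemic) | COc1cc(C)c2c(c1C)Oc1c(c(C)c(O)c3c1C(OC)OC3=O)OC2=O
F7 | step 15 | benzyl carbonate of the depsidone lactol (racemic) | COc1cc(C)c2c(c1C)Oc1c(c(C)c(O)c3c1C(OC(=O)OCc4ccccc4)OC3=O)OC2=O
F8 | step 15 | benzyl carbonate of the depsidone lactol, (R) at the acetal carbon | COc1cc(C)c2c(c1C)Oc1c(c(C)c(O)c3c1[C@@H](OC(=O)OCc4ccccc4)OC3=O)OC2=O
F9 | step 16 | allyl carbonate of the depsidone lactol, (S) at the acetal carbon | COc1cc(C)c2c(c1C)Oc1c(c(C)c(O)c3c1[C@H](OC(=O)OCC=C)OC3=O)OC2=O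
F10 | step 7 | 3-methoxyprop-2-ynoic 2,4,6-trichlorobenzoic anhydride | COC#CC(=O)OC(=O)c1c(Cl)cc(Cl)cc1Cl
F11 | step 7 | 1-methoxyhexa-2,4-diyn-1-ol (racemic hemiacetal) | CC#CC#CC(O)OC
A1 | alternative 1 | dihydrodepsidone with ring B closed (racemic at the ring A methyl-bearing carbon) | COC1=C(C)C2=C(C(C)C1)C(=O)Oc1c(C)c(O)c(C(=O)OCc3ccccc3)c(C(OC)OC)c1O2
A2 | alternative 2 | depsidone phthalide acetate | COc1cc(C)c2c(c1C)Oc1c(c(C)c(OC(C)=O)c3c1COC3=O)OC2=O
A3 | alternative 3 | aryloxy cyclohexane-1,3-dione ester (mixture of stereoisomers) | COC(=O)C1C(=O)C(C)C(=O)C(Oc2c(C)c(OC)cc(C)c2C(=O)OC(C)(C)C)C1C(OC)OC
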